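The readings are calculated with made-up constants; noise was put on by code.

I decided to leave the rates alone and read the answer from the two products, since what is asked is a comparison of them.

all flasks: left-handed substrate 0.10 M; right-handed substrate 0.10 M; gas 34 mM (held)
- Wednesday's: catalyst 0.099 mM; run made earlier
- Sunday's: catalyst 0.27 mM; run made earlier
- east: catalyst 0.080 mM; time 1.0 h
- north-west: catalyst 0.12 mM; time 1.0 h
- north-east: catalyst 0.20 mM; time 1.0 h

| run | time / min | left-handed product / % | right-handed product / % | left-handed substrate / % |
|---|---|---|---|---|
| Wednesday's | 3.00 | 1.3 | 0 | 48.5 |
| Wednesday's | 6.00 | 3.9 | 0 | 47.6 |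
| Wednesday's | 10.0 | 5.4 | 0.1 | 45.0 |
| Wednesday's | 15.0 | 9.0 | 0.7 | 43.2 |
| Wednesday's | 25.0 | 14.1 | 1.2 | 39.6 |
| Wednesday's | 40.0 | 20.5 | 0.5 | 37.0 |
| Sunday's | 3.00 | 1.9 | 0 | 48.4 |
| Sunday's | 8.00 | 8.7 | 0.2 | 42.3 |
| Sunday's | 15.0 | 18.9 | 0.7 | 35.6 |
| Sunday's | 25.0 | 27.7 | 1.6 | 30.3 |
| Sunday's | 30.0 | 31.3 | 1.6 | 28.0 |
| Sunday's | 40.0 | 36.7 | 1.5 | 26.2 |

(scatter of a reading: 0.5 percentage points)

- catalyst is single-handed; left-handed substrate and right-handed substrate are mirror images of each other, charged as a racemate, each of them at the stated concentration
- what was read earlier has a scatter of 0.5 percentage points, one standard deviation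
- at the start none of the gas is in solution
- an excess is the difference of the two amounts in percent of their sum
- "hardly changes" means that all values lie within two and a half points (for a concentration: within two and a half percent of the largest)

- excess of left-handed product over right-handed product at the end for east, north-west, north-east, in this order
- how that number moves from the first to the last of them (falls all the way / falls, then rises / rises all the way / hardly changes / rises, then falls)

The asked number is the enantiomeric excess. With f as left-handed product over right-handed product, it is f less one, over f plus one. Single readings of the right-handed product were poor: in Wednesday's run it read 1.2% and then 0.5%, with a scatter of 0.5 percentage points. So I summed the last three readings of each product. Wednesday's run gave 18.2, an excess of 89.6%. Sunday's run gave 20.4, an excess of 90.6%. Both runs pooled gave the pooled product ratio f = 19.6, an excess of 90.3%.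

My second way went through the substrates. The balance gave the right-handed substrate, so left-handed over right-handed substrate at the last reading was 0.881 in Wednesday's run and 0.736 in Sunday's run. If each product grows with its own substrate, f follows that ratio, and a small fractional change in f moves the excess by 2/f of that fraction. So, taking the last ratio for the whole run, Sunday's run should lie lower, by about 1.7 points. Here the two ways parted, for the products put Sunday's run higher by 1.0 point. I distrusted the products for this slope, since Wednesday's three right-handed readings summed to 2.40%, each with a scatter of 0.5 points. The runs span a factor of 2.73 in catalyst and the asked flasks 2.50, though east starts below Wednesday's run. I committed to about 90.3%, sinking slightly: hardly changes.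

The forecast gave 91.5%, 91% and 90.5%, shape hardly changes; more catalyst shifts the substrates, and that, in its words, “lowers the excess only slightly”.

The flasks gave 89.8%, 89.4% and 88.8%, shape hardly changes.

    reagent + catalyst + right-handed substrate → catalyst + right-handed product (k = 380 M⁻² min⁻¹)
    left-handed substrate ⇌ right-handed substrate (k = 0.0380 min⁻¹)
    catalyst ⇌ dormant form (K = 3.70, k = 0.0330 min⁻¹)
    reagent + catalyst + left-handed substrate → catalyst + left-handed product (k = 7700 M⁻² min⁻¹)
    gas ⇌ reagent, rate k5*(csat - [reagent]) (kL = 0.250 min⁻¹)

In east at the end, the left-handed route used reagent 19 times as fast as the right-handed route; the carried f, a ratio of amounts read in the earlier runs, was 19.6. Divided by f, north-east's left-handed product of 39.4% at the end gives 2.01% of right-handed product, and that flask held 2.34%.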